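You want target, but free catalyst turns it into its isomer, so ask two things: how much starting material is converted, and how target and isomer divide what was converted.

    catalyst intermediate C → catalyst intermediate D (k1 = 73 /min)
    reagent + free catalyst → catalyst intermediate A (k2 = 1700 /M/min)
    catalyst intermediate D → free catalyst + target (k3 = 93 /min)
    target + free catalyst ⇌ isomer of the product + free catalyst, rate k4*[free catalyst]*[target] forward; the back reaction follows from the equilibrium constant (K4 = 0.18, k4 = 1900 /M/min)
    starting material + catalyst intermediate B → catalyst intermediate C (k5 = 1800 /M/min)
    starting material + catalyst intermediate D → spent catalyst (k6 = 1.4 /M/min)
    catalyst intermediate A → catalyst intermediate B (k7 = 270 /min)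

the same everywhere: free catalyst 0.25 mM

|  | starting material | reagent | time | remark |
|---|---|---|---|---|
| Saturday's | 0.050 M | 0.0600 M (fed, over 25.0 min) | 25 min | a stirred flask in which reagent is dosed at a steady rate over 25.0 min without added volume, worked up at 25 min |
| Tuesday's | 0.050 M (fed, over 25.0 min) | 0.0600 M | 25 min | a stirred flask in which starting material is dosed at a steady rate over 25.0 min without added volume, worked up at 25 min |
| Monday's | 0.050 M | 0.0600 M |  | one stirred flow tank at steady state, fed with the mixture as stated, mean residence time 25 min |
| Sunday's | 0.050 M | 0.0600 M | 25 min | everything together in a closed stirred flask, run for 25 min |

- percentages count the starting material that a species holds: one spent catalyst counts as two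
- the stated concentrations are those of everything mixed, before any reaction; amounts are the same in each set-up
- the feed brings no volume worth counting
- run time (Saturday's): 25 min

* the set-up with the highest amount of target at the outlet or at the end, in percent of the starting material put in ("none" if the first two lie within 2 percentage points) (Saturday's / Tuesday's / Monday's / Sunday's / none)
* amount of target at the outlet or at the end, in percent of the starting material put in, Saturday's
* amount of target at the outlet or at the end, in percent of the starting material put in, Tuesday's
* amount of target at the outlet or at the end, in percent of the starting material put in, Monday's
* amount of target at the outlet or at the end, in percent of the starting material put in, Sunday's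

Begin at the far end. Suppose the starting material is converted and the isomerisation has come to balance. Each part of target then stands beside 0.18 parts of isomer, so target holds 84.7% of the converted material. Call this the equilibrium share: target over target plus isomer at balance. Your rule, once balance stands, is that target equals the share times what was converted.

Now take the near end, Sunday's flask. One turn of the catalyst, with both partners at their charge, takes 0.0491 min. Sunday's charge needs 200 turns, so 9.81 min, which is shorter than the 25 min allowed. The waits for reagent and starting material lengthen as both fall. Add them up over Sunday's run, ignoring catalyst loss, and I find 0.109% of the starting material left. So the first figure for Sunday's is the share itself.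

The weak link is the balance. By its forward rate alone, with free catalyst as charged, target has a half-life of 1.46 min, shorter than the run. But with both partners at their charge the catalyst stands free for 20.0% of a turn, so that figure flatters. Reforge it. Free catalyst stands in both the capture of reagent and the isomerisation, so it cancels in their ratio, the selectivity factor 1.12. Isomer then trails its balance by a lag in converted material: its own share times c(reagent) over that factor. For Sunday's flask the charges put c(reagent) near 0.0100 M at the end, so I reckon the lag at 1.36 mM, less than the charge. That lifts my figure for target to 85.2%, and I commit to this for Sunday's. For the other three I commit to no figure. I pick Sunday's, where both partners stand at their charge from the first minute.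

The forecast names Sunday's, with 84.9% there, 76.2% for Saturday's, 73.5% for Monday's and 71.1% for Tuesday's, on the ground “Treat the cycle as quasi-steady”.

The flask gives 85.0% for Sunday's, 76.4% for Saturday's, 73.5% for Monday's and 72.6% for Tuesday's, so Sunday's leads. Sunday's stands 0.30 percentage points above the equilibrium share. Saturday's flask ends with 10.4% of its starting material unconverted, and the equilibrium share of the other 89.6% is 75.9%, beside its 76.4%. Left until 250 min, Saturday's flask stands at 85.1%.

The numbers of this flask stand for no real mixture.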